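## Analysis of the target

Atom labels used throughout: Ca is the quaternary carbon bearing the ether CH2 (Ce), the dienyl chain, Cc and Cd. Cb is the ether carbon bearing the CH(CH3)CHO arm, whose CH is C-alpha. Cc is the C(CH3)OH carbon, Cd the CH bearing the 3-hydroxypropyl arm, and Cg and Ch are the ring CH2 groups next to Cb and Cc.

The core of 34 is a 6-oxabicyclo[3.2.1]octane. The cyclohexane Ca–Cc–Ch–Cg–Cb–Cd has its 1,3-related carbons Ca and Cb tied a second time by the bridge Ce–O, so Ca, Ce, O, Cb and Cd form a tetrahydrofuran. Ca is an all-carbon quaternary centre and Cb a fully substituted ether carbon, and they flank the methine Cd. With the tertiary carbinol Cc there are four contiguous ring stereocentres, (1S,2S,5R,8S) in bicycle numbering. The arm on Cd points to the side of the CH2–O bridge (equatorial on the carbocycle). On Cc the hydroxyl is equatorial and the methyl axial, anti to the bridge. A fifth centre, C-alpha (S), lies outside the ring next to the aldehyde. Two more, (1R,5S) and cis, sit in the tetramethylcyclohexenyl end group, far from the core, so each half must be enantiopure on its own. The aldehyde is the most delicate group: its α-hydrogen epimerises, and base can expel the β-ether oxygen and open the tetrahydrofuran. The (E,E)-diene with its doubly allylic ring CH, the tertiary alcohol and the free primary alcohol also limit the late chemistry. The strategy rests on one feature: Ca and Cb are joined twice, by Cd and by Ce–O. Taking out CH2=O leaves a Ca–Cb bond, that is a cyclopropane Ca–Cd–Cb fused to a cyclopentanone, with acceptors on Ca and a donor on Cb.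

## Retrosynthetic reasoning

**End game (34 back to 31).** The aldehyde and the free primary alcohol are unveiled last. 34 comes from 33 by loss of the two remaining silyl groups under buffered fluoride. 33 comes from 32 by oxidation of the one free primary alcohol, and 32 from 31 by selective loss of the primary triethylsilyl group. Base is avoided after the aldehyde exists.

**Chain to diene bond (31 to 23 and 29).** The bond between the second chain CH2 and the first diene carbon is cut. It is the only C(sp3)–C(sp2) bond that joins two halves of similar size. Forward, an alkylborane made from the vinyl group of 23 couples with the alkenyl iodide 29 with retention of the (E,E) geometry. 29 comes from the cis ketone 25 through the enyne 27, and 25 is separated from the commercial mixture 24.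

**Vinyl group (23 to 20).** The vinyl group on Ca is traced to the ester of 20 through alcohol 21 and aldehyde 22. The ester is the second acceptor that the key step needs, so it must be there anyway. Both hydroxyls are silylated in 20, because the β-hydroxy aldehyde would otherwise be open to retro-aldol cleavage under the ylide.

**C-alpha (19 to 17).** The C-alpha hydrogen and the CH2–O bond are cut, which leads back to the isopropenyl group of 17. The isopropenyl group is kept this long because it is the donor of the key step. The hydroboration must come before the vinyl group exists, since a dialkylborane would not tell the two terminal alkenes apart.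

**Methyl on Cc (17 to 16).** The Cc–CH3 bond is cut, leaving the ketone of 16, the other acceptor of the key step. The forward addition must come from the face anti to the CH2–O bridge.

**Key disconnection (16 to 14 and 15).** The Cb–O and Ca–Ce bonds are cut, which removes formaldehyde 15 and leaves the bicyclo[3.1.0]hexanone ketoester 14. Two skeletal bonds, the tetrahydrofuran and the enlargement of the five-membered ketone to the six-membered one come from a single step. Which epimer of 14 at Cd is needed has to be worked out: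

- It is tempting to picture CH2O slipping into the Ca–Cb bond, so that an exo arm would end next to the new bridge. That picture implies front-side substitution at both carbons, which donor–acceptor cyclopropanes do not show.
- The aldehyde oxygen enters at the donor carbon anti to the bond that leaves. In the fused system this inversion at Cb puts the oxygen on the ring face that carried the ester and the isopropenyl group.
- The CH2 can reach Ca only on that same face, so Ca is inverted as well.
- On the perimeter ring this face is the one of the endo substituent of Cd. The arm must therefore be endo in 14, cis to Cg across the cyclopropane.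

**Cyclopropane (14 to 13 to 12).** The Ca–Cb and Ca–Cd bonds are cut to the diazo ketoester 13, made from 12 by diazo transfer. The carbenoid addition is stereospecific, so the endo arm requires the alkene of 13 in which the arm is cis to the tether. A chiral copper catalyst sets the absolute configuration of all three ring carbons.

**Acyclic chain (12 back to 1, 7 and 10).** The bond between the γ-carbon of 10 and the allylic carbon of bromide 9 is cut. 9 comes from dienol 8, and 8 from 2-bromopropene 7 and the alkenylstannane 6. 6 is reached from alkyne 2 (from 1) through ynoate 4 and stannyl enoate 5. The syn hydrostannation of 4 is what fixes the arm cis to the future tether.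

## Alternatives that were turned down

**Alternative 1: both tertiary oxygens from singlet oxygen.**
- Disconnection: Cb–O and Cc–O are traced to O2.
- Forward key step: sensitised singlet oxygen adds across the 1,4-positions of cyclohexadiene A2 to give endoperoxide A1. Reduction of the O–O bond, saturation of the alkene and Williamson closure of the Cb oxygen onto Ce would follow.
- For it: one step sets both tertiary C–O bonds, and they are necessarily cis, as the ether oxygen and the Cc hydroxyl are in 34. The ether then closes by SN2 at primary Ce, with no cation at Cb.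
- Against it: oxygen must add to the diene face syn to the arm on Cd, the more hindered face, so the outcome rests on direction by the free CH2OH of A2. Ene reactions at the Cc methyl, at C-alpha and at Cd compete. A2 already holds the quaternary Ca, Cd and an epimerisable C-alpha next to the diene, and reaching it would be long. The two-carbon ester arm must later be extended by an olefination that forms the trisubstituted alkene with uncertain geometry.
- Comparison: it is stronger at Cc, where the chosen route depends on the face taken by a methyl nucleophile. The chosen route offers a precursor made in nine steps, the bicycle in one step, and a stereoretentive coupling for the diene.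

**Alternative 2: etherification of the Ca methyl by a hypoiodite relay.**
- Disconnection: the Ce–O bond.
- Forward key step: the hypoiodite of tertiary alcohol A4 (PhI(OAc)2, I2, light) gives an alkoxyl radical that takes a hydrogen from the axial methyl on Ca through a six-membered transition state. The iodinated carbon is then displaced by the oxygen to give A3.
- For it: this remote functionalisation is well established, so no new method is needed. The configuration at Cb is fixed before the ring closes, and the carbocycle can be built by conventional chemistry.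
- Against it: a tertiary alkoxyl radical fragments easily, here by loss of the C-alpha side chain or by ring opening. The C2 hydrogens of the arm on Cd are reachable through an equally good six-membered transition state, are secondary, and sit on the same face as the oxygen in the required isomer. A4 must be made with four contiguous stereocentres without any help from the key step. The CH2CO2Me group needs a one-carbon homologation and then an olefination to the trisubstituted alkene.
- Comparison: it is stronger on precedent. The chosen route builds the skeleton while it sets Ca and Cb, and needs far fewer steps.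

**Alternative 3: radical closure across an oxepane.**
- Disconnection: the Cd–Cb bond.
- Forward key step: Bu3SnH generates a secondary radical at Cd from either carbinol epimer of xanthate A6. Its 5-exo addition to the β-carbon of the exocyclic alkoxyacrylate closes the tetrahydrofuran and the carbocycle together and gives A5.
- For it: radical additions to β-alkoxyacrylates are dependable, the step is stereoconvergent at the radical carbon, the Cb–O bond is already in place, and C-alpha arrives at the ester oxidation level.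
- Against it: the acceptor carbon is fully substituted, so simple reduction of the radical competes. C-alpha is set by hydrogen transfer to an ester radical next to a new quaternary centre, with no clear control. The orientation of the arm depends on the conformation of a seven-membered ring. A6 is a long target in itself (oxepane, quaternary Ca, tertiary ether at Cc, tetrasubstituted enol ether). The allyl group is one carbon off and again ends in an olefination.
- Comparison: it is stronger in the predictability of ring formation. The chosen route reaches its precursor from three simple materials and ends with a geometry-retaining coupling, at the price of an untested annulation.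

Key step: step 10

## Route

Remark: commercial α-irone (24) is taken to be a racemic mixture of cis and trans isomers, so the single cis enantiomer 25 has to be separated from it before use (step 17).

Step 1
Reactants: 1 pent-4-yn-1-ol
Product: 2 tert-butyl(dimethyl)(pent-4-yn-1-yloxy)silane
Conditions: TBSCl, imidazole, CH2Cl2, 0 °C → rt
Reagents that add atoms: tert-butyl(chloro)dimethylsilane, CC(C)(C)[Si](C)(C)Cl
Why: Silylation of a primary alcohol; the ether masks the future 3-hydroxypropyl arm through all organometallic steps and is taken off last.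

Step 2
Reactants: 2 tert-butyl(dimethyl)(pent-4-yn-1-yloxy)silane
Product: 4 methyl 6-{[tert-butyl(dimethyl)silyl]oxy}hex-2-ynoate, via lithium acetylide 3 (not isolated)
Conditions: n-BuLi, THF, −78 °C; then ClCO2Me, −78 → 0 °C
Reagents that add atoms: methyl chloroformate, COC(=O)Cl
Why: Acylation of a lithium acetylide with a chloroformate; the ester polarises the alkyne so that the next step is regioselective.

Step 3
Reactants: 4 methyl 6-{[tert-butyl(dimethyl)silyl]oxy}hex-2-ynoate
Product: 5 methyl (2E)-6-{[tert-butyl(dimethyl)silyl]oxy}-2-(tributylstannyl)hex-2-enoate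
Conditions: Bu3SnH, Pd(PPh3)4 (2 mol %), THF, 0 °C → rt
Reagents that add atoms: tributyltin hydride, CCCC[SnH](CCCC)CCCC
Why: Palladium-catalysed hydrostannation of an alkynoate adds H and Sn syn with tin on the α-carbon, so the chain and the ester end cis; this geometry later puts the arm cis to the tether.

Step 4
Reactants: 5 methyl (2E)-6-{[tert-butyl(dimethyl)silyl]oxy}-2-(tributylstannyl)hex-2-enoate
Product: 6 (2E)-6-{[tert-butyl(dimethyl)silyl]oxy}-2-(tributylstannyl)hex-2-en-1-ol
Conditions: i-Bu2AlH (2.5 equiv), CH2Cl2, −78 °C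
Reagents that add atoms: none
Why: 1,2-Reduction of the enoate to the allylic alcohol, to which the alkenylstannane is inert; reducing before the coupling avoids a cross-conjugated dienoate that would be prone to Diels–Alder dimerisation.

Step 5
Reactants: 6 (2E)-6-{[tert-butyl(dimethyl)silyl]oxy}-2-(tributylstannyl)hex-2-en-1-ol; 7 2-bromopropene
Product: 8 (2Z)-6-{[tert-butyl(dimethyl)silyl]oxy}-2-(prop-1-en-2-yl)hex-2-en-1-ol
Conditions: Pd(PPh3)4 (5 mol %), CuI (10 mol %), CsF, DMF, 45 °C
Reagents that add atoms: none
Why: Stille coupling with retention at both sp2 carbons; CuI and fluoride speed the transmetalation of the α-branched stannane, and the chain stays cis to CH2OH.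

Step 6
Reactants: 8 (2Z)-6-{[tert-butyl(dimethyl)silyl]oxy}-2-(prop-1-en-2-yl)hex-2-en-1-ol
Product: 9 {[(4Z)-5-(bromomethyl)-6-methylhepta-4,6-dien-1-yl]oxy}(tert-butyl)dimethylsilane
Conditions: CBr4, PPh3, CH2Cl2, 0 °C
Reagents that add atoms: carbon tetrabromide, BrC(Br)(Br)Br
Why: Appel bromination of a primary allylic alcohol under neutral conditions that spare the silyl ether and the alkene geometry; the bromide is used at once.

Step 7
Reactants: 10 methyl acetoacetate; 9 {[(4Z)-5-(bromomethyl)-6-methylhepta-4,6-dien-1-yl]oxy}(tert-butyl)dimethylsilane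
Product: 12 methyl (6E)-10-{[tert-butyl(dimethyl)silyl]oxy}-3-oxo-6-(prop-1-en-2-yl)dec-6-enoate, via sodium lithium dianion of methyl acetoacetate 11 (not isolated)
Conditions: NaH, THF, 0 °C; n-BuLi, 0 °C; then 9, 0 °C → rt; H2O
Reagents that add atoms: none
Why: γ-Alkylation of an acetoacetate dianion: the terminal carbanion is the more reactive site and displaces the primary allylic bromide by SN2, giving the δ,ε-unsaturated β-ketoester with the alkene untouched.

Step 8
Reactants: 12 methyl (6E)-10-{[tert-butyl(dimethyl)silyl]oxy}-3-oxo-6-(prop-1-en-2-yl)dec-6-enoate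
Product: 13 methyl (6E)-10-{[tert-butyl(dimethyl)silyl]oxy}-2-diazo-3-oxo-6-(prop-1-en-2-yl)dec-6-enoate
Conditions: 4-acetamidobenzenesulfonyl azide, Et3N, MeCN, 0 °C → rt
Reagents that add atoms: 4-acetamidobenzenesulfonyl azide, CC(=O)Nc1ccc(cc1)S(=O)(=O)N=[N+]=[N-]
Why: Regitz diazo transfer to the active methylene of a β-ketoester.

Step 9
Reactants: 13 methyl (6E)-10-{[tert-butyl(dimethyl)silyl]oxy}-2-diazo-3-oxo-6-(prop-1-en-2-yl)dec-6-enoate
Product: 14 methyl (1S,5S,6R)-6-(3-{[tert-butyl(dimethyl)silyl]oxy}propyl)-2-oxo-5-(prop-1-en-2-yl)bicyclo[3.1.0]hexane-1-carboxylate (arm endo)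
Conditions: [Cu(MeCN)4]PF6 (5 mol %), 2,2′-(propane-2,2-diyl)bis[(4S)-4-tert-butyl-4,5-dihydro-1,3-oxazole] (6 mol %), toluene, 50 °C, slow addition of 13
Reagents that add atoms: none
Why: Intramolecular cyclopropanation by a copper carbenoid of an α-diazo-β-ketoester; the five-membered ring closes onto the trisubstituted alkene and the syn addition carries the alkene geometry over, so the arm cis to the tether ends endo. The chiral bis(oxazoline) selects the alkene face and so sets C1, C5 and C6 together; the ligand antipode is taken if the sense proves opposite.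

Step 10
Reactants: 14 methyl (1S,5S,6R)-6-(3-{[tert-butyl(dimethyl)silyl]oxy}propyl)-2-oxo-5-(prop-1-en-2-yl)bicyclo[3.1.0]hexane-1-carboxylate; 15 formaldehyde
Product: 16 methyl (1R,5R,8S)-8-(3-{[tert-butyl(dimethyl)silyl]oxy}propyl)-2-oxo-5-(prop-1-en-2-yl)-6-oxabicyclo[3.2.1]octane-1-carboxylate
Conditions: Sn(OTf)2 (10–20 mol %), monomeric CH2O (about 5 equiv, cracked from paraformaldehyde, in CH2Cl2), 4 Å MS, CH2Cl2, −78 → −20 °C
Reagents that add atoms: none
Why: Proposed new method: Sn(OTf)2 chelates the β-ketoester of 14 and polarises the Ca–Cb bond toward Cb, the only cyclopropane carbon that is tertiary and allylic; the oxygen of 15 attacks Cb from the rear of that bond while Ca becomes a tin enolate, which then closes on the O-alkylated formaldehyde carbon. The closest known reaction type is the Lewis-acid-catalysed (3+2) annulation of donor–acceptor cyclopropanes with aldehydes to tetrahydrofurans, which has not been run with formaldehyde or with a fused, fully substituted donor carbon. The tetrahydrofuran is the one ring that closes, by an aldol-type attack of the enolate carbon on the oxocarbenium carbon (five-membered, formally 5-endo-trig at the C=O+ unit and exo to the enolate), the same closure as in the known annulations; the six-membered carbocycle is not closed but arises because Cd stays bonded to both termini while the cyclopropane bond opens. Cb is set by inversion, and Ca by the tether, since the CH2 can reach the enolate only on the face that now carries the oxygen. Both new bonds therefore lie on the face that held the ester and the isopropenyl group in 14, which is the face of the endo arm, so the arm ends syn to the CH2–O bridge as in 34. The step needs cleavage of Ca–Cb and not Ca–Cd (secured by the isopropenyl donor), capture at Cb and not at the CH2 end of the allyl system (tight ion pair, five- over seven-membered closure), capture faster than proton loss (low temperature, excess of the small aldehyde), and no free cation, which would uncouple the result at Cd from the cyclopropane geometry. Internal capture by the ketone or ester oxygen is excluded because either would give a bridgehead enol ether.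

Step 11
Reactants: 16 methyl (1R,5R,8S)-8-(3-{[tert-butyl(dimethyl)silyl]oxy}propyl)-2-oxo-5-(prop-1-en-2-yl)-6-oxabicyclo[3.2.1]octane-1-carboxylate
Product: 17 methyl (1R,2S,5R,8S)-8-(3-{[tert-butyl(dimethyl)silyl]oxy}propyl)-2-hydroxy-2-methyl-5-(prop-1-en-2-yl)-6-oxabicyclo[3.2.1]octane-1-carboxylate
Conditions: MeMgBr, CeCl3, THF, −78 °C
Reagents that add atoms: methylmagnesium bromide, C[Mg]Br
Why: Cerium-mediated 1,2-addition of a methyl Grignard reagent to the ketone, which is more electrophilic than the hindered ester and is little enolised under these conditions. The axial CH2 of the oxygen bridge on neighbouring Ca blocks the equatorial approach, so the methyl should enter axially, anti to the bridge, leaving the hydroxyl equatorial as in 34.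

Step 12
Reactants: 17 methyl (1R,2S,5R,8S)-8-(3-{[tert-butyl(dimethyl)silyl]oxy}propyl)-2-hydroxy-2-methyl-5-(prop-1-en-2-yl)-6-oxabicyclo[3.2.1]octane-1-carboxylate
Product: 19 methyl (1R,2S,5R,8S)-8-(3-{[tert-butyl(dimethyl)silyl]oxy}propyl)-2-hydroxy-5-[(2R)-1-hydroxypropan-2-yl]-2-methyl-6-oxabicyclo[3.2.1]octane-1-carboxylate, via B-alkyl-9-borabicyclo[3.3.1]nonane 18 (not isolated)
Conditions: 9-BBN (3 equiv), THF, rt → 45 °C; then 30% H2O2, aq. NaOAc, 0 °C → rt
Reagents that add atoms: hydrogen peroxide, OO
Why: Anti-Markovnikov hydroboration–oxidation of the 1,1-disubstituted alkene. In the favoured transition state the one-carbon bridge Cd lies anti to the incoming borane, the small ring oxygen sits beside the CH2 terminus where boron binds, and Cg sits beside the methyl; hydrogen is then delivered to the face that gives the (2R)-CH(CH3)CH2OH group, which is the C-alpha configuration of 34.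

Step 13
Reactants: 19 methyl (1R,2S,5R,8S)-8-(3-{[tert-butyl(dimethyl)silyl]oxy}propyl)-2-hydroxy-5-[(2R)-1-hydroxypropan-2-yl]-2-methyl-6-oxabicyclo[3.2.1]octane-1-carboxylate
Product: 20 methyl (1R,2S,5R,8S)-8-(3-{[tert-butyl(dimethyl)silyl]oxy}propyl)-2-methyl-2-[(triethylsilyl)oxy]-5-{(2R)-1-[(triethylsilyl)oxy]propan-2-yl}-6-oxabicyclo[3.2.1]octane-1-carboxylate
Conditions: TESOTf (3 equiv), 2,6-lutidine, CH2Cl2, −78 → 0 °C
Reagents that add atoms: triethylsilyl trifluoromethanesulfonate, CC[Si](CC)(CC)OS(=O)(=O)C(F)(F)F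
Why: Silylation of the primary and the hindered tertiary alcohol with a silyl triflate; the tertiary ether blocks retro-aldol cleavage at the coming β-oxy aldehyde stage, and the primary triethylsilyl ether can later be removed beside the tert-butyldimethylsilyl ether.

Step 14
Reactants: 20 methyl (1R,2S,5R,8S)-8-(3-{[tert-butyl(dimethyl)silyl]oxy}propyl)-2-methyl-2-[(triethylsilyl)oxy]-5-{(2R)-1-[(triethylsilyl)oxy]propan-2-yl}-6-oxabicyclo[3.2.1]octane-1-carboxylate
Product: 21 [(1R,2S,5R,8S)-8-(3-{[tert-butyl(dimethyl)silyl]oxy}propyl)-2-methyl-2-[(triethylsilyl)oxy]-5-{(2R)-1-[(triethylsilyl)oxy]propan-2-yl}-6-oxabicyclo[3.2.1]octan-1-yl]methanol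
Conditions: i-Bu2AlH (4 equiv), CH2Cl2, −78 → 0 °C
Reagents that add atoms: none
Why: Hydride reduction of the neopentyl ester to the primary alcohol; the silyl ethers are inert, and full reduction is more dependable here than stopping at the aldehyde.

Step 15
Reactants: 21 [(1R,2S,5R,8S)-8-(3-{[tert-butyl(dimethyl)silyl]oxy}propyl)-2-methyl-2-[(triethylsilyl)oxy]-5-{(2R)-1-[(triethylsilyl)oxy]propan-2-yl}-6-oxabicyclo[3.2.1]octan-1-yl]methanol
Product: 22 (1R,2S,5R,8S)-8-(3-{[tert-butyl(dimethyl)silyl]oxy}propyl)-2-methyl-2-[(triethylsilyl)oxy]-5-{(2R)-1-[(triethylsilyl)oxy]propan-2-yl}-6-oxabicyclo[3.2.1]octane-1-carbaldehyde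
Conditions: Dess–Martin periodinane, NaHCO3, CH2Cl2, 0 °C → rt
Reagents that add atoms: none
Why: Dess–Martin oxidation of a hindered primary alcohol to a non-enolisable aldehyde under buffered, nearly neutral conditions.

Step 16
Reactants: 22 (1R,2S,5R,8S)-8-(3-{[tert-butyl(dimethyl)silyl]oxy}propyl)-2-methyl-2-[(triethylsilyl)oxy]-5-{(2R)-1-[(triethylsilyl)oxy]propan-2-yl}-6-oxabicyclo[3.2.1]octane-1-carbaldehyde
Product: 23 tert-butyl(dimethyl){3-[(1S,2S,5R,8S)-1-ethenyl-2-methyl-2-[(triethylsilyl)oxy]-5-{(2R)-1-[(triethylsilyl)oxy]propan-2-yl}-6-oxabicyclo[3.2.1]octan-8-yl]propoxy}silane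
Conditions: Ph3PCH3Br, KN(SiMe3)2, THF, 0 °C → rt
Reagents that add atoms: methyltriphenylphosphonium bromide, [Br-].C[P+](c1ccccc1)(c1ccccc1)c1ccccc1
Why: Wittig methylenation; the small, reactive ylide reaches the neopentyl aldehyde, which cannot epimerise.

Step 17
Reactants: 24 α-irone (commercial mixture of isomers)
Product: 25 (3E)-4-[(1R,5S)-2,5,6,6-tetramethylcyclohex-2-en-1-yl]but-3-en-2-one (cis isomer)
Conditions: preparative HPLC on silica (hexane/EtOAc) to take the cis diastereomer; then preparative HPLC on cellulose tris(3,5-dimethylphenylcarbamate) (hexane/i-PrOH)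
Reagents that add atoms: none
Why: A resolution by chromatography, first of diastereomers and then of enantiomers on a chiral stationary phase; no bond is made or broken and the configuration of the end group is fixed here.

Step 18
Reactants: 25 (3E)-4-[(1R,5S)-2,5,6,6-tetramethylcyclohex-2-en-1-yl]but-3-en-2-one
Product: 27 (4S,6R)-6-[(1E)-but-1-en-3-yn-1-yl]-1,4,5,5-tetramethylcyclohex-1-ene, via dienyl diethyl phosphate 26 (not isolated)
Conditions: LiN(i-Pr)2 (1.05 equiv), THF, −78 °C; ClP(O)(OEt)2, −78 °C → rt; then LiN(i-Pr)2 (2.2 equiv), −78 °C; H2O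
Reagents that add atoms: none
Why: Conversion of a methyl ketone into a terminal alkyne: kinetic enolisation at the methyl group, O-phosphorylation and β-elimination of the enol phosphate. The doubly allylic ring hydrogen is far less acidic, so at −78 °C the cis relationship should be kept.

Step 19
Reactants: 27 (4S,6R)-6-[(1E)-but-1-en-3-yn-1-yl]-1,4,5,5-tetramethylcyclohex-1-ene
Product: 29 (4S,6R)-6-[(1E,3E)-4-iodo-3-methylbuta-1,3-dien-1-yl]-1,4,5,5-tetramethylcyclohex-1-ene, via alkenyldimethylalane 28 (not isolated)
Conditions: Me3Al, Cp2ZrCl2 (0.25 equiv), CH2Cl2, 0 °C → rt; then I2, THF, −30 → 0 °C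
Reagents that add atoms: trimethylaluminium, C[Al](C)C; iodine, II
Why: Zirconium-catalysed carboalumination of the terminal alkyne (Negishi) adds methyl and aluminium syn, with methyl on the inner carbon; iodinolysis with retention gives the (E)-trisubstituted alkenyl iodide, and the other alkenes do not react.

Step 20
Reactants: 23 tert-butyl(dimethyl){3-[(1S,2S,5R,8S)-1-ethenyl-2-methyl-2-[(triethylsilyl)oxy]-5-{(2R)-1-[(triethylsilyl)oxy]propan-2-yl}-6-oxabicyclo[3.2.1]octan-8-yl]propoxy}silane; 29 (4S,6R)-6-[(1E,3E)-4-iodo-3-methylbuta-1,3-dien-1-yl]-1,4,5,5-tetramethylcyclohex-1-ene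
Product: 31 tert-butyl(dimethyl){3-[(1S,2S,5R,8S)-2-methyl-1-{(3E,5E)-4-methyl-6-[(1R,5S)-2,5,6,6-tetramethylcyclohex-2-en-1-yl]hexa-3,5-dien-1-yl}-2-[(triethylsilyl)oxy]-5-{(2R)-1-[(triethylsilyl)oxy]propan-2-yl}-6-oxabicyclo[3.2.1]octan-8-yl]propoxy}silane, via B-alkyl-9-borabicyclo[3.3.1]nonane 30 (not isolated)
Conditions: 9-BBN, THF, rt; then 29, Pd(dppf)Cl2 (5 mol %), AsPh3, aq. K3PO4, DMF, rt
Reagents that add atoms: none
Why: B-alkyl Suzuki–Miyaura coupling: the only alkene of 23 is hydroborated at its terminus and the primary alkylborane couples with the alkenyl iodide with retention of the (E,E) geometry; no stereocentre is touched.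

Step 21
Reactants: 31 tert-butyl(dimethyl){3-[(1S,2S,5R,8S)-2-methyl-1-{(3E,5E)-4-methyl-6-[(1R,5S)-2,5,6,6-tetramethylcyclohex-2-en-1-yl]hexa-3,5-dien-1-yl}-2-[(triethylsilyl)oxy]-5-{(2R)-1-[(triethylsilyl)oxy]propan-2-yl}-6-oxabicyclo[3.2.1]octan-8-yl]propoxy}silane
Product: 32 (2R)-2-[(1S,2S,5R,8S)-8-(3-{[tert-butyl(dimethyl)silyl]oxy}propyl)-2-methyl-1-{(3E,5E)-4-methyl-6-[(1R,5S)-2,5,6,6-tetramethylcyclohex-2-en-1-yl]hexa-3,5-dien-1-yl}-2-[(triethylsilyl)oxy]-6-oxabicyclo[3.2.1]octan-5-yl]propan-1-ol
Conditions: PPTS, MeOH/CH2Cl2, 0 °C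
Reagents that add atoms: none
Why: Acid-catalysed methanolysis of a silyl ether: the primary triethylsilyl ether cleaves much faster than the primary tert-butyldimethylsilyl ether or the hindered tertiary triethylsilyl ether.

Step 22
Reactants: 32 (2R)-2-[(1S,2S,5R,8S)-8-(3-{[tert-butyl(dimethyl)silyl]oxy}propyl)-2-methyl-1-{(3E,5E)-4-methyl-6-[(1R,5S)-2,5,6,6-tetramethylcyclohex-2-en-1-yl]hexa-3,5-dien-1-yl}-2-[(triethylsilyl)oxy]-6-oxabicyclo[3.2.1]octan-5-yl]propan-1-ol
Product: 33 (2S)-2-[(1S,2S,5R,8S)-8-(3-{[tert-butyl(dimethyl)silyl]oxy}propyl)-2-methyl-1-{(3E,5E)-4-methyl-6-[(1R,5S)-2,5,6,6-tetramethylcyclohex-2-en-1-yl]hexa-3,5-dien-1-yl}-2-[(triethylsilyl)oxy]-6-oxabicyclo[3.2.1]octan-5-yl]propanal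
Conditions: Dess–Martin periodinane, NaHCO3, CH2Cl2, 0 °C
Reagents that add atoms: none
Why: Dess–Martin oxidation under buffered conditions, which spare the diene and should not epimerise C-alpha; the descriptor changes from R to S only because the priorities change.

Step 23
Reactants: 33 (2S)-2-[(1S,2S,5R,8S)-8-(3-{[tert-butyl(dimethyl)silyl]oxy}propyl)-2-methyl-1-{(3E,5E)-4-methyl-6-[(1R,5S)-2,5,6,6-tetramethylcyclohex-2-en-1-yl]hexa-3,5-dien-1-yl}-2-[(triethylsilyl)oxy]-6-oxabicyclo[3.2.1]octan-5-yl]propanal
Product: 34 (2S)-2-[(1S,2S,5R,8S)-2-hydroxy-8-(3-hydroxypropyl)-2-methyl-1-{(3E,5E)-4-methyl-6-[(1R,5S)-2,5,6,6-tetramethylcyclohex-2-en-1-yl]hexa-3,5-dien-1-yl}-6-oxabicyclo[3.2.1]octan-5-yl]propanal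
Conditions: HF·pyridine, pyridine, THF, 0 °C → rt
Reagents that add atoms: none
Why: Fluoride-mediated desilylation of both remaining silyl ethers in a buffered, slightly acidic medium; this avoids the basic conditions under which the aldehyde could epimerise or expel the β-ether oxygen.

## Compound list

1 | pent-4-yn-1-ol | C#CCCCO | starting material
2 | tert-butyl(dimethyl)(pent-4-yn-1-yloxy)silane | C#CCCCO[Si](C)(C)C(C)(C)C | intermediate
3 | lithium acetylide of 2 | [Li]C#CCCCO[Si](C)(C)C(C)(C)C | intermediate (not isolated)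
4 | methyl 6-{[tert-butyl(dimethyl)silyl]oxy}hex-2-ynoate | COC(=O)C#CCCCO[Si](C)(C)C(C)(C)C | intermediate
5 | methyl (2E)-6-{[tert-butyl(dimethyl)silyl]oxy}-2-(tributylstannyl)hex-2-enoate | COC(=O)/C([Sn](CCCC)(CCCC)CCCC)=C\CCCO[Si](C)(C)C(C)(C)C | intermediate
6 | (2E)-6-{[tert-butyl(dimethyl)silyl]oxy}-2-(tributylstannyl)hex-2-en-1-ol | OC/C([Sn](CCCC)(CCCC)CCCC)=C\CCCO[Si](C)(C)C(C)(C)C | intermediate
7 | 2-bromopropene | CC(Br)=C | starting material
8 | (2Z)-6-{[tert-butyl(dimethyl)silyl]oxy}-2-(prop-1-en-2-yl)hex-2-en-1-ol | OC/C(C(C)=C)=C\CCCO[Si](C)(C)C(C)(C)C | intermediate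
9 | {[(4Z)-5-(bromomethyl)-6-methylhepta-4,6-dien-1-yl]oxy}(tert-butyl)dimethylsilane | BrC/C(C(C)=C)=C\CCCO[Si](C)(C)C(C)(C)C | intermediate
10 | methyl acetoacetate (methyl 3-oxobutanoate) | COC(=O)CC(C)=O | starting material
11 | sodium lithium dianion of methyl acetoacetate | [Na+].[Li+].COC(=O)[CH-]C(=O)[CH2-] | intermediate (not isolated)
12 | methyl (6E)-10-{[tert-butyl(dimethyl)silyl]oxy}-3-oxo-6-(prop-1-en-2-yl)dec-6-enoate | COC(=O)CC(=O)CC/C(C(C)=C)=C\CCCO[Si](C)(C)C(C)(C)C | intermediate
13 | methyl (6E)-10-{[tert-butyl(dimethyl)silyl]oxy}-2-diazo-3-oxo-6-(prop-1-en-2-yl)dec-6-enoate | COC(=O)C(=[N+]=[N-])C(=O)CC/C(C(C)=C)=C\CCCO[Si](C)(C)C(C)(C)C | intermediate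
14 | methyl (1S,5S,6R)-6-(3-{[tert-butyl(dimethyl)silyl]oxy}propyl)-2-oxo-5-(prop-1-en-2-yl)bicyclo[3.1.0]hexane-1-carboxylate (arm endo) | COC(=O)[C@]12C(=O)CC[C@@]1(C(C)=C)[C@H]2CCCO[Si](C)(C)C(C)(C)C | intermediate
15 | formaldehyde (monomer, cracked from commercial paraformaldehyde) | C=O | starting material
16 | methyl (1R,5R,8S)-8-(3-{[tert-butyl(dimethyl)silyl]oxy}propyl)-2-oxo-5-(prop-1-en-2-yl)-6-oxabicyclo[3.2.1]octane-1-carboxylate | COC(=O)[C@]12CO[C@](C(C)=C)(CCC1=O)[C@H]2CCCO[Si](C)(C)C(C)(C)C | intermediate
17 | methyl (1R,2S,5R,8S)-8-(3-{[tert-butyl(dimethyl)silyl]oxy}propyl)-2-hydroxy-2-methyl-5-(prop-1-en-2-yl)-6-oxabicyclo[3.2.1]octane-1-carboxylate | COC(=O)[C@]12CO[C@](C(C)=C)(CC[C@]1(C)O)[C@H]2CCCO[Si](C)(C)C(C)(C)C | intermediate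
18 | B-alkyl-9-borabicyclo[3.3.1]nonane from 17 (boron on the terminal carbon of the former isopropenyl group) | COC(=O)[C@]12CO[C@]([C@H](C)CB3C4CCCC3CCC4)(CC[C@]1(C)O)[C@H]2CCCO[Si](C)(C)C(C)(C)C | intermediate (not isolated)
19 | methyl (1R,2S,5R,8S)-8-(3-{[tert-butyl(dimethyl)silyl]oxy}propyl)-2-hydroxy-5-[(2R)-1-hydroxypropan-2-yl]-2-methyl-6-oxabicyclo[3.2.1]octane-1-carboxylate | COC(=O)[C@]12CO[C@]([C@H](C)CO)(CC[C@]1(C)O)[C@H]2CCCO[Si](C)(C)C(C)(C)C | intermediate
20 | methyl (1R,2S,5R,8S)-8-(3-{[tert-butyl(dimethyl)silyl]oxy}propyl)-2-methyl-2-[(triethylsilyl)oxy]-5-{(2R)-1-[(triethylsilyl)oxy]propan-2-yl}-6-oxabicyclo[3.2.1]octane-1-carboxylate | COC(=O)[C@]12CO[C@]([C@H](C)CO[Si](CC)(CC)CC)(CC[C@]1(C)O[Si](CC)(CC)CC)[C@H]2CCCO[Si](C)(C)C(C)(C)C | intermediate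
21 | [(1R,2S,5R,8S)-8-(3-{[tert-butyl(dimethyl)silyl]oxy}propyl)-2-methyl-2-[(triethylsilyl)oxy]-5-{(2R)-1-[(triethylsilyl)oxy]propan-2-yl}-6-oxabicyclo[3.2.1]octan-1-yl]methanol | OC[C@]12CO[C@]([C@H](C)CO[Si](CC)(CC)CC)(CC[C@]1(C)O[Si](CC)(CC)CC)[C@H]2CCCO[Si](C)(C)C(C)(C)C | intermediate
22 | (1R,2S,5R,8S)-8-(3-{[tert-butyl(dimethyl)silyl]oxy}propyl)-2-methyl-2-[(triethylsilyl)oxy]-5-{(2R)-1-[(triethylsilyl)oxy]propan-2-yl}-6-oxabicyclo[3.2.1]octane-1-carbaldehyde | O=C[C@]12CO[C@]([C@H](C)CO[Si](CC)(CC)CC)(CC[C@]1(C)O[Si](CC)(CC)CC)[C@H]2CCCO[Si](C)(C)C(C)(C)C | intermediate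
23 | tert-butyl(dimethyl){3-[(1S,2S,5R,8S)-1-ethenyl-2-methyl-2-[(triethylsilyl)oxy]-5-{(2R)-1-[(triethylsilyl)oxy]propan-2-yl}-6-oxabicyclo[3.2.1]octan-8-yl]propoxy}silane | C=C[C@]12CO[C@]([C@H](C)CO[Si](CC)(CC)CC)(CC[C@]1(C)O[Si](CC)(CC)CC)[C@H]2CCCO[Si](C)(C)C(C)(C)C | intermediate
24 | α-irone, (3E)-4-(2,5,6,6-tetramethylcyclohex-2-en-1-yl)but-3-en-2-one, commercial mixture of isomers | CC1=CCC(C)C(C)(C)C1/C=C/C(C)=O | starting material
25 | (3E)-4-[(1R,5S)-2,5,6,6-tetramethylcyclohex-2-en-1-yl]but-3-en-2-one (cis isomer) | CC1=CC[C@H](C)C(C)(C)[C@@H]1/C=C/C(C)=O | intermediate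
26 | diethyl (3E)-4-[(1R,5S)-2,5,6,6-tetramethylcyclohex-2-en-1-yl]buta-1,3-dien-2-yl phosphate | CC1=CC[C@H](C)C(C)(C)[C@@H]1/C=C/C(=C)OP(=O)(OCC)OCC | intermediate (not isolated)
27 | (4S,6R)-6-[(1E)-but-1-en-3-yn-1-yl]-1,4,5,5-tetramethylcyclohex-1-ene | CC1=CC[C@H](C)C(C)(C)[C@@H]1/C=C/C#C | intermediate
28 | dimethyl{(1E,3E)-2-methyl-4-[(1R,5S)-2,5,6,6-tetramethylcyclohex-2-en-1-yl]buta-1,3-dien-1-yl}alumane | CC1=CC[C@H](C)C(C)(C)[C@@H]1/C=C/C(C)=C/[Al](C)C | intermediate (not isolated)
29 | (4S,6R)-6-[(1E,3E)-4-iodo-3-methylbuta-1,3-dien-1-yl]-1,4,5,5-tetramethylcyclohex-1-ene | CC1=CC[C@H](C)C(C)(C)[C@@H]1/C=C/C(C)=C/I | intermediate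
30 | B-alkyl-9-borabicyclo[3.3.1]nonane from 23 (boron on the terminal carbon of the former vinyl group) | B1(C2CCCC1CCC2)CC[C@]12CO[C@]([C@H](C)CO[Si](CC)(CC)CC)(CC[C@]1(C)O[Si](CC)(CC)CC)[C@H]2CCCO[Si](C)(C)C(C)(C)C | intermediate (not isolated)
31 | tert-butyl(dimethyl){3-[(1S,2S,5R,8S)-2-methyl-1-{(3E,5E)-4-methyl-6-[(1R,5S)-2,5,6,6-tetramethylcyclohex-2-en-1-yl]hexa-3,5-dien-1-yl}-2-[(triethylsilyl)oxy]-5-{(2R)-1-[(triethylsilyl)oxy]propan-2-yl}-6-oxabicyclo[3.2.1]octan-8-yl]propoxy}silane | CC1=CC[C@H](C)C(C)(C)[C@@H]1/C=C/C(C)=C/CC[C@]12CO[C@]([C@H](C)CO[Si](CC)(CC)CC)(CC[C@]1(C)O[Si](CC)(CC)CC)[C@H]2CCCO[Si](C)(C)C(C)(C)C | intermediate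
32 | (2R)-2-[(1S,2S,5R,8S)-8-(3-{[tert-butyl(dimethyl)silyl]oxy}propyl)-2-methyl-1-{(3E,5E)-4-methyl-6-[(1R,5S)-2,5,6,6-tetramethylcyclohex-2-en-1-yl]hexa-3,5-dien-1-yl}-2-[(triethylsilyl)oxy]-6-oxabicyclo[3.2.1]octan-5-yl]propan-1-ol | CC1=CC[C@H](C)C(C)(C)[C@@H]1/C=C/C(C)=C/CC[C@]12CO[C@]([C@H](C)CO)(CC[C@]1(C)O[Si](CC)(CC)CC)[C@H]2CCCO[Si](C)(C)C(C)(C)C | intermediate
33 | (2S)-2-[(1S,2S,5R,8S)-8-(3-{[tert-butyl(dimethyl)silyl]oxy}propyl)-2-methyl-1-{(3E,5E)-4-methyl-6-[(1R,5S)-2,5,6,6-tetramethylcyclohex-2-en-1-yl]hexa-3,5-dien-1-yl}-2-[(triethylsilyl)oxy]-6-oxabicyclo[3.2.1]octan-5-yl]propanal | CC1=CC[C@H](C)C(C)(C)[C@@H]1/C=C/C(C)=C/CC[C@]12CO[C@]([C@H](C)C=O)(CC[C@]1(C)O[Si](CC)(CC)CC)[C@H]2CCCO[Si](C)(C)C(C)(C)C | intermediate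
34 | (2S)-2-[(1S,2S,5R,8S)-2-hydroxy-8-(3-hydroxypropyl)-2-methyl-1-{(3E,5E)-4-methyl-6-[(1R,5S)-2,5,6,6-tetramethylcyclohex-2-en-1-yl]hexa-3,5-dien-1-yl}-6-oxabicyclo[3.2.1]octan-5-yl]propanal | CC1=CC[C@H](C)C(C)(C)[C@@H]1/C=C/C(C)=C/CC[C@]12CO[C@]([C@H](C)C=O)(CC[C@]1(C)O)[C@H]2CCCO | target

## Step count and least certain steps

Total step count: 23. Longest linear sequence: 20 steps (steps 1–16 and 20–23). The side branch to 29 (steps 17–19) has 3 steps.

**Step 10 (key step, proposed new method).** Several things can go wrong.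
- The Ca–Cb bond may ionise without capture by the weakly nucleophilic formaldehyde. Proton loss to dienes, or a hydride shift to the conjugated enone ester, would then take over.
- Capture may occur at the CH2 end of the allyl system.
- A free cation may form, so that the new bridge is no longer tied to the face of the endo arm.
- The silyl ether oxygen of the arm may compete as an internal nucleophile, and the monomeric aldehyde may oligomerise on the Lewis acid.

**Step 12.** Poor facial selectivity in the hydroboration next to the fully substituted ether carbon would give a mixture at C-alpha, because the preference rests only on the conformation about the Cb–C(isopropenyl) bond. The fallback replaces substrate control by catalyst control and runs from 17 to 19. A copper hydride formed from CuCl, KOt-Bu and one enantiomer of DTBM-SEGPHOS adds pinacolborane across the 1,1-disubstituted alkene. This gives methyl (1R,2S,5S,8S)-8-(3-{[tert-butyl(dimethyl)silyl]oxy}propyl)-2-hydroxy-2-methyl-5-[(2R)-1-(4,4,5,5-tetramethyl-1,3,2-dioxaborolan-2-yl)propan-2-yl]-6-oxabicyclo[3.2.1]octane-1-carboxylate F1, which H2O2 and aqueous NaOAc oxidise to 19.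

**Step 11.** The methyl group may be delivered from the side of the CH2–O bridge (wrong epimer at Cc), and enolisation toward Ch or attack on the ester may compete. The two faces differ only by the axial bridge CH2 against two axial hydrogens. The fallback builds the carbinol in another way and runs from 16 to 17. Dimethylsulfonium methylide (Me3S+ I−, KN(SiMe3)2, THF), a small nucleophile known for axial delivery to cyclohexanones, should give the spiro-epoxide methyl (1R,2S,5R,8S)-8-(3-{[tert-butyl(dimethyl)silyl]oxy}propyl)-5-(prop-1-en-2-yl)spiro[6-oxabicyclo[3.2.1]octane-2,2′-oxirane]-1-carboxylate F2, with its oxygen in the place of the hydroxyl of 17. Opening at the CH2 with LiI and AcOH gives the iodohydrin methyl (1R,2S,5R,8S)-8-(3-{[tert-butyl(dimethyl)silyl]oxy}propyl)-2-hydroxy-2-(iodomethyl)-5-(prop-1-en-2-yl)-6-oxabicyclo[3.2.1]octane-1-carboxylate F3. Radical deiodination with Bu3SnH and AIBN leaves the methyl group of 17. The ester and the isopropenyl group survive all three operations.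

**Step 9.** Enantioselection by the copper bis(oxazoline) catalyst may be incomplete with a small methyl ester, and addition to the isopropenyl group or later opening of the vinylcyclopropane may take part of the material. A minor enantiomer carried forward would in any case become a separable diastereomer after step 20. The fallback replaces asymmetric induction by resolution and runs from 13 to 14. The cyclopropanation is run with achiral Cu(acac)2, and the racemate is separated on a chiral stationary phase. The unwanted enantiomer, methyl (1R,5R,6S)-6-(3-{[tert-butyl(dimethyl)silyl]oxy}propyl)-2-oxo-5-(prop-1-en-2-yl)bicyclo[3.1.0]hexane-1-carboxylate F4, is set aside.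

**Step 5.** Transmetalation of the α-branched alkenylstannane may be slow, so that protodestannylation or coupling at the neighbouring carbon competes. The fallback swaps the roles of the partners and runs from 6 to 8. Iododestannylation of 6 with I2 in CH2Cl2 gives (2E)-6-{[tert-butyl(dimethyl)silyl]oxy}-2-iodohex-2-en-1-ol F5 with retention. A Suzuki–Miyaura coupling with isopropenylboronic acid pinacol ester (Pd(dppf)Cl2, aq. K3PO4, dioxane) then gives 8.

## Further compounds

F1 | step 12 | methyl (1R,2S,5S,8S)-8-(3-{[tert-butyl(dimethyl)silyl]oxy}propyl)-2-hydroxy-2-methyl-5-[(2R)-1-(4,4,5,5-tetramethyl-1,3,2-dioxaborolan-2-yl)propan-2-yl]-6-oxabicyclo[3.2.1]octane-1-carboxylate | COC(=O)[C@]12CO[C@]([C@H](C)CB3OC(C)(C)C(C)(C)O3)(CC[C@]1(C)O)[C@H]2CCCO[Si](C)(C)C(C)(C)C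
F2 | step 11 | methyl (1R,2S,5R,8S)-8-(3-{[tert-butyl(dimethyl)silyl]oxy}propyl)-5-(prop-1-en-2-yl)spiro[6-oxabicyclo[3.2.1]octane-2,2′-oxirane]-1-carboxylate | COC(=O)[C@]12CO[C@](C(C)=C)(CC[C@@]13CO3)[C@H]2CCCO[Si](C)(C)C(C)(C)C
F3 | step 11 | methyl (1R,2S,5R,8S)-8-(3-{[tert-butyl(dimethyl)silyl]oxy}propyl)-2-hydroxy-2-(iodomethyl)-5-(prop-1-en-2-yl)-6-oxabicyclo[3.2.1]octane-1-carboxylate | COC(=O)[C@]12CO[C@](C(C)=C)(CC[C@]1(CI)O)[C@H]2CCCO[Si](C)(C)C(C)(C)C
F4 | step 9 | methyl (1R,5R,6S)-6-(3-{[tert-butyl(dimethyl)silyl]oxy}propyl)-2-oxo-5-(prop-1-en-2-yl)bicyclo[3.1.0]hexane-1-carboxylate (enantiomer of 14) | COC(=O)[C@@]12C(=O)CC[C@]1(C(C)=C)[C@@H]2CCCO[Si](C)(C)C(C)(C)C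
F5 | step 5 | (2E)-6-{[tert-butyl(dimethyl)silyl]oxy}-2-iodohex-2-en-1-ol | OC/C(I)=C\CCCO[Si](C)(C)C(C)(C)C
A1 | alternative 1 | endoperoxide: 2,3-dioxabicyclo[2.2.2]oct-5-ene with methyl on Cc, the PMB-protected 1-hydroxypropan-2-yl group on Cb, hydroxymethyl and 2-(pivaloyloxy)ethyl on Ca and the silyl-protected arm on Cd | CC(C)(C)C(=O)OCC[C@]1(CO)[C@@]2(C)OO[C@@](C=C2)([C@H](C)COCc3ccc(OC)cc3)[C@H]1CCCO[Si](C)(C)C(C)(C)C
A2 | alternative 1 | 1,4-disubstituted cyclohexa-1,3-diene precursor of A1 | CC(C)(C)C(=O)OCC[C@]1(CO)C(C)=CC=C([C@H](C)COCc2ccc(OC)cc2)[C@H]1CCCO[Si](C)(C)C(C)(C)C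
A3 | alternative 2 | bridged ether: 6-oxabicyclo[3.2.1]octane with CH2CO2Me on Ca, acetate on Cc, silyl-protected 1-hydroxypropan-2-yl on Cb and the TBDPS-protected arm on Cd | COC(=O)C[C@]12CO[C@]([C@H](C)CO[Si](C)(C)C(C)(C)C)(CC[C@]1(C)OC(C)=O)[C@H]2CCCO[Si](c1ccccc1)(c1ccccc1)C(C)(C)C
A4 | alternative 2 | tertiary alcohol precursor of A3 with an axial methyl on Ca | COC(=O)C[C@@]1(C)[C@H](CCCO[Si](c2ccccc2)(c2ccccc2)C(C)(C)C)[C@@](O)([C@H](C)CO[Si](C)(C)C(C)(C)C)CC[C@]1(C)OC(C)=O
A5 | alternative 3 | bridged ether ester: 6-oxabicyclo[3.2.1]octane with allyl on Ca, triethylsilyl ether on Cc, methyl propanoate arm on Cb and the silyl-protected arm on Cd | C=CC[C@]12CO[C@]([C@H](C)C(=O)OC)(CC[C@]1(C)O[Si](CC)(CC)CC)[C@H]2CCCO[Si](C)(C)C(C)(C)C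
A6 | alternative 3 | oxepane xanthate precursor of A5 with the exocyclic alkoxyacrylate (either carbinol epimer) | C=CC[C@]1(C(OC(=S)SC)CCCO[Si](C)(C)C(C)(C)C)COC(=C(C)C(=O)OC)CC[C@]1(C)O[Si](CC)(CC)CC
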